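**Plan**

- Retrosynthetic cuts, in order: the C17 tert-butyl ester; the C6–O acyl bond (with inversion); C12–C13 (side chain from 3-bromofuranone); C11=C12 (back to a lactol); then C5–C6 and C9–C10 together, with O6–C11 kept as a lactone.
- Enabling feature (labdane numbering): O–C6, C7=C8 with its C17 carboxyl, C9 and C11 are the O1–C6, C5=C4(CO2R), C3 and C2 atoms of a 2-pyranone-4-carboxylate. The two bonds joining this unit to ring A end on the alkene carbons C5 and C10 of 1,3,3-trimethylcyclohexene.
- Forward: the pyranone (Stobbe condensation, cyclodehydration) and the alkene (enol triflate, reduction) are made separately. Ring A is preformed; ring B closes in the [4+2] as a lactone-bridged bicyclo[2.2.2]octene. The bridge is opened (lactol, Wittig) and the butenolide is joined by B-alkyl Suzuki coupling.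
- Stereochemistry: C9/C10 from the endo, suprafacial cycloaddition (absolute sense by resolution of the adduct); C5 by epimerisation through the C6 ketone; C6 by α-face hydride delivery, then Mitsunobu inversion; the acyl centre from (R)-2-methylbutanoic acid.

Key step: step 5

Remark 1: labdane numbering is used (ring A C1–C5/C10, ring B C5–C10, C17 on C8, C11–C16 on C9, C18/C19 on C4, C20 on C10); α/β refer to the usual drawing with C20 β; "16,15-olide" is the α-substituted butenolide (C16=O on C13, C15H2–O).
Remark 2: the cycloaddition of step 5 is assumed to give the racemic endo adduct; it is resolved by preparative SFC on a chiral phase directly after the step, and 11 is drawn and carried on as the enantiomer needed.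
Remark 3: 2 is sold as an aqueous solution and is used after extraction and drying; 15 and 21 are taken as commercial.

Step 1
Reactants: 1 di-tert-butyl succinate; 2 2,2-dimethoxyacetaldehyde
Product: 3 (E)-3-(tert-butoxycarbonyl)-5,5-dimethoxypent-3-enoic acid
Conditions: KOtBu, tBuOH, rt to 50 °C; then cold 1 M HCl to pH 3
Reagents that add atoms: none
Why: Stobbe condensation: the succinate enolate adds to the non-enolisable aldehyde, the aldolate closes to a paraconate lactone and E1cB opening should give the half-ester with the acetal carbon cis to CH2CO2H (E alkene), the geometry the pyranone closure needs.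

Step 2
Reactants: 3 (E)-3-(tert-butoxycarbonyl)-5,5-dimethoxypent-3-enoic acid
Product: 6 tert-butyl 2-oxo-2H-pyran-4-carboxylate, via lactol 4 (not isolated), via acetate 5 (not isolated)
Conditions: 2 M HCl–THF (1:4), rt; then Ac2O, Et3N, DMAP (cat.), CH2Cl2, 0 °C to rt
Reagents that add atoms: none
Why: Acetal hydrolysis lets the cis carboxylic acid close onto the aldehyde as a six-membered pseudo-acid, and acetylation followed by base-induced vinylogous 1,4-elimination of acetate (E1cB from the acidic C3–H) should give the 2-pyranone, a cyclodehydration of the kind used for 5-oxopentenoic acids, under conditions that spare the tert-butyl ester.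

Step 3
Reactants: 7 2,2,6-trimethylcyclohexanone
Product: 9 2,6,6-trimethylcyclohex-1-en-1-yl trifluoromethanesulfonate, via lithium enolate 8 (not isolated)
Conditions: LDA, THF, −78 to 0 °C; then PhNTf2, −78 °C to rt
Reagents that add atoms: N-phenylbis(trifluoromethanesulfonimide), O=S(=O)(N(c1ccccc1)S(=O)(=O)C(F)(F)F)C(F)(F)F
Why: The ketone has a single α-hydrogen, so deprotonation gives one enolate, and its O-sulfonylation (enol triflate formation) fixes the double bond between the methyl-bearing carbon and the former carbonyl carbon.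

Step 4
Reactants: 9 2,6,6-trimethylcyclohex-1-en-1-yl trifluoromethanesulfonate
Product: 10 1,3,3-trimethylcyclohexene
Conditions: Pd(OAc)2 (3 mol%), PPh3 (6 mol%), HCO2H, Bu3N, DMF, 60 °C
Reagents that add atoms: none
Why: Palladium-catalysed formate reduction of an enol triflate (oxidative addition, formate exchange, loss of CO2, C–H reductive elimination) replaces OTf by H without moving the double bond.

Step 5
Reactants: 6 tert-butyl 2-oxo-2H-pyran-4-carboxylate; 10 1,3,3-trimethylcyclohexene
Product: 11 tert-butyl 6β-hydroxy-12,13,14,15,16-pentanor-5β-labd-7-ene-11,17-dioate 11,6-lactone (endo adduct; 5β-H 9α-H 10β-CH3)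
Conditions: 10 (5 equiv), CH2Cl2, 13 kbar, 50 °C; then preparative SFC on a chiral stationary phase
Reagents that add atoms: none
Why: Proposed new method: an inverse-electron-demand [4+2] in which the electron-poor pyranone is the 4π partner and the unactivated, hindered trisubstituted ring alkene the 2π partner, run under high pressure because the strongly negative activation volume should let the pair combine near 50 °C, below the temperature at which the bridged adduct loses CO2; the closest known reaction types are the high-pressure or Lewis-acid cycloaddition of ester-substituted 2-pyranones with enol ethers (bridge kept) and the thermal intramolecular addition of 2-pyranones to unactivated trisubstituted alkenes, neither shown for an intermolecular hindered cycloalkene. Ring B closes as a six-membered carbocycle by a concerted, asynchronous, suprafacial–suprafacial cycloaddition (C5–C6 leading, C9–C10 lagging) and is held as a boat by the O–C11 lactone bridge. C5 and C10 are cis because the alkene adds suprafacially; C6 and C9 are fixed as bridgeheads of the lactone; C9 is related to C10 by the endo arrangement (ring A under the new C7=C8 bond, C20 and H5 towards the lactone), which the pressure (more compact transition state) and the clash of C20 with the tert-butyl ester in the exo mode should favour. The step sets no absolute configuration, hence the resolution. The regiochemistry needed is bonding of the less substituted alkene carbon C5 to the oxygen-bearing pyranone carbon: this is the unhindered terminus of the lactone-conjugated diene, positive charge then builds at tertiary C10, and the bulk of the tert-butyl ester next to pyranone C3 should weaken the competing pull of the ester.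

Step 6
Reactants: 11 tert-butyl 6β-hydroxy-12,13,14,15,16-pentanor-5β-labd-7-ene-11,17-dioate 11,6-lactone
Product: 12 tert-butyl 6β,11-epoxy-11-hydroxy-12,13,14,15,16-pentanor-5β-labd-7-en-17-oate (bridged lactol; both C11 epimers)
Conditions: DIBAL-H (1.2 equiv), CH2Cl2, −78 °C; aq. Rochelle salt
Reagents that add atoms: none
Why: Partial reduction of a lactone with DIBAL-H: the strained, non-conjugated bridged lactone is far more electrophilic than the hindered conjugated tert-butyl ester and its aluminium hemiacetal is stable at −78 °C, so reduction should stop at the lactol.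

Step 7
Reactants: 12 tert-butyl 6β,11-epoxy-11-hydroxy-12,13,14,15,16-pentanor-5β-labd-7-en-17-oate
Product: 14 tert-butyl 6β-hydroxy-13,14,15,16-tetranor-5β-labda-7,11-dien-17-oate (9β-vinyl; cis-fused), via hydroxy aldehyde 13 (not isolated)
Conditions: Ph3PCH3Br, KHMDS, THF, 0 °C; then 12, −78 to 0 °C
Reagents that add atoms: methyltriphenylphosphonium bromide, C[P+](c1ccccc1)(c1ccccc1)c1ccccc1.[Br-]
Why: Wittig methylenation of a lactol through its ring-opened hydroxy aldehyde: opening relieves the strain of the bicycle, and the unhindered ylide at low temperature should trap the aldehyde faster than the hindered C9–H is removed, so C9 keeps its configuration and O6 is released as the free alcohol.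

Step 8
Reactants: 14 tert-butyl 6β-hydroxy-13,14,15,16-tetranor-5β-labda-7,11-dien-17-oate; 15 3-bromofuran-2(5H)-one
Product: 17 tert-butyl 6β-hydroxy-5β-labda-7,13-dien-16,15-olid-17-oate, via B-alkyl borane 16 (not isolated)
Conditions: 9-BBN (2.5 equiv), THF, 0 °C to rt; then 15, Pd(dppf)Cl2 (5 mol%), AsPh3, Cs2CO3, DMF–H2O, rt
Reagents that add atoms: none
Why: Hydroboration with 9-BBN is anti-Markovnikov and should touch only the terminal vinyl group (the conjugated trisubstituted C7=C8 is inert and the alcohol is merely borylated), and the B-alkyl borane then undergoes B-alkyl Suzuki–Miyaura coupling with the α-bromobutenolide to form C12–C13.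

Step 9
Reactants: 17 tert-butyl 6β-hydroxy-5β-labda-7,13-dien-16,15-olid-17-oate
Product: 18 tert-butyl 6-oxo-5β-labda-7,13-dien-16,15-olid-17-oate
Conditions: Dess–Martin periodinane, CH2Cl2, 0 °C to rt
Reagents that add atoms: none
Why: Dess–Martin oxidation converts the secondary allylic alcohol into the enone under neutral conditions, which spares the epimerisable C5 and C9 centres and the butenolide.

Step 10
Reactants: 18 tert-butyl 6-oxo-5β-labda-7,13-dien-16,15-olid-17-oate
Product: 19 tert-butyl 6-oxolabda-7,13-dien-16,15-olid-17-oate (5α-H; trans-fused)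
Conditions: DBU (0.2 equiv), toluene, 0 °C to rt; AcOH quench once 18 is consumed
Reagents that add atoms: none
Why: Base-catalysed epimerisation through the C5 enolate: the α′-hydrogen at C5 is the kinetically most acidic position of the enone and the trans-fused 4,4,10-trimethyl decalin is the more stable ring fusion, so catalytic base should convert 18 into 19 before the γ-hydrogen at C9 is touched, with reprotonation from the α face, anti to C20, setting 5α-H.

Step 11
Reactants: 19 tert-butyl 6-oxolabda-7,13-dien-16,15-olid-17-oate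
Product: 20 tert-butyl 6β-hydroxylabda-7,13-dien-16,15-olid-17-oate
Conditions: NaBH4, CeCl3·7H2O, MeOH, −78 °C
Reagents that add atoms: none
Why: Luche reduction is 1,2-selective for the enone carbonyl and leaves ester and butenolide, and hydride should add from the α face because the β face of C6 is screened by the axial C19 and C20 methyl groups, giving the 6β (pseudo-axial) alcohol.

Step 12
Reactants: 20 tert-butyl 6β-hydroxylabda-7,13-dien-16,15-olid-17-oate; 21 (R)-2-methylbutanoic acid
Product: 22 tert-butyl 6α-[(2R)-2-methylbutanoyloxy]labda-7,13-dien-16,15-olid-17-oate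
Conditions: PPh3, DIAD, toluene, 0 °C to rt
Reagents that add atoms: none
Why: Mitsunobu esterification: the alcohol is activated as its oxyphosphonium ion and displaced by the carboxylate from the open α face in an SN2 step at the allylic carbon, so C6 is inverted to the 6α-ester while the stereocentre of the acid is not involved.

Step 13
Reactants: 22 tert-butyl 6α-[(2R)-2-methylbutanoyloxy]labda-7,13-dien-16,15-olid-17-oate
Product: 23 6α-[(2R)-2-methylbutanoyloxy]labda-7,13-dien-16,15-olid-17-oic acid (CNP0150853.1)
Conditions: TFA–CH2Cl2 (1:4), 0 °C to rt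
Reagents that add atoms: none
Why: Acidolysis of the tert-butyl ester (loss of isobutene via the tert-butyl cation) frees the C17 acid without base or nucleophile, so the butenolide, the allylic secondary ester and its α-stereocentre should survive.

**Compound list**

1 | di-tert-butyl succinate | CC(C)(C)OC(=O)CCC(=O)OC(C)(C)C | starting material
2 | 2,2-dimethoxyacetaldehyde | COC(OC)C=O | starting material
3 | (E)-3-(tert-butoxycarbonyl)-5,5-dimethoxypent-3-enoic acid | OC(=O)C/C(=C\C(OC)OC)C(=O)OC(C)(C)C | intermediate
4 | tert-butyl 6-hydroxy-2-oxo-3,6-dihydro-2H-pyran-4-carboxylate (racemic lactol) | O=C1CC(C(=O)OC(C)(C)C)=CC(O)O1 | intermediate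
5 | tert-butyl 6-acetoxy-2-oxo-3,6-dihydro-2H-pyran-4-carboxylate (racemic) | CC(=O)OC1OC(=O)CC(C(=O)OC(C)(C)C)=C1 | intermediate
6 | tert-butyl 2-oxo-2H-pyran-4-carboxylate | O=C1C=C(C(=O)OC(C)(C)C)C=CO1 | intermediate
7 | 2,2,6-trimethylcyclohexanone | CC1CCCC(C)(C)C1=O | starting material
8 | lithium 2,6,6-trimethylcyclohex-1-en-1-olate | [Li]OC1=C(C)CCCC1(C)C | intermediate
9 | 2,6,6-trimethylcyclohex-1-en-1-yl trifluoromethanesulfonate | CC1=C(OS(=O)(=O)C(F)(F)F)C(C)(C)CCC1 | intermediate
10 | 1,3,3-trimethylcyclohexene | CC1=CC(C)(C)CCC1 | intermediate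
11 | tert-butyl 6β-hydroxy-12,13,14,15,16-pentanor-5β-labd-7-ene-11,17-dioate 11,6-lactone (endo adduct, resolved) | O=C1O[C@@H]2C=C(C(=O)OC(C)(C)C)[C@H]1[C@@]3(C)CCCC(C)(C)[C@@H]23 | intermediate
12 | tert-butyl 6β,11-epoxy-11-hydroxy-12,13,14,15,16-pentanor-5β-labd-7-en-17-oate (bridged lactol, both C11 epimers) | OC1O[C@@H]2C=C(C(=O)OC(C)(C)C)[C@H]1[C@@]3(C)CCCC(C)(C)[C@@H]23 | intermediate
13 | tert-butyl 6β-hydroxy-11-oxo-12,13,14,15,16-pentanor-5β-labd-7-en-17-oate (open hydroxy aldehyde) | O[C@@H]1C=C(C(=O)OC(C)(C)C)[C@H](C=O)[C@@]2(C)CCCC(C)(C)[C@@H]12 | intermediate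
14 | tert-butyl 6β-hydroxy-13,14,15,16-tetranor-5β-labda-7,11-dien-17-oate | O[C@@H]1C=C(C(=O)OC(C)(C)C)[C@H](C=C)[C@@]2(C)CCCC(C)(C)[C@@H]12 | intermediate
15 | 3-bromofuran-2(5H)-one | O=C1OCC=C1Br | starting material
16 | tert-butyl 12-(9-borabicyclo[3.3.1]nonan-9-yl)-6β-(9-borabicyclo[3.3.1]nonan-9-yloxy)-13,14,15,16-tetranor-5β-labd-7-en-17-oate | B1(C2CCCC1CCC2)O[C@@H]1C=C(C(=O)OC(C)(C)C)[C@H](CCB2C3CCCC2CCC3)[C@@]2(C)CCCC(C)(C)[C@@H]12 | intermediate
17 | tert-butyl 6β-hydroxy-5β-labda-7,13-dien-16,15-olid-17-oate | O[C@@H]1C=C(C(=O)OC(C)(C)C)[C@H](CCC2=CCOC2=O)[C@@]2(C)CCCC(C)(C)[C@@H]12 | intermediate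
18 | tert-butyl 6-oxo-5β-labda-7,13-dien-16,15-olid-17-oate | O=C1C=C(C(=O)OC(C)(C)C)[C@H](CCC2=CCOC2=O)[C@@]2(C)CCCC(C)(C)[C@@H]12 | intermediate
19 | tert-butyl 6-oxolabda-7,13-dien-16,15-olid-17-oate (5α-H, trans-fused) | O=C1C=C(C(=O)OC(C)(C)C)[C@H](CCC2=CCOC2=O)[C@@]2(C)CCCC(C)(C)[C@H]12 | intermediate
20 | tert-butyl 6β-hydroxylabda-7,13-dien-16,15-olid-17-oate | O[C@@H]1C=C(C(=O)OC(C)(C)C)[C@H](CCC2=CCOC2=O)[C@@]2(C)CCCC(C)(C)[C@H]12 | intermediate
21 | (R)-2-methylbutanoic acid | CC[C@@H](C)C(=O)O | starting material
22 | tert-butyl 6α-[(2R)-2-methylbutanoyloxy]labda-7,13-dien-16,15-olid-17-oate | CC[C@@H](C)C(=O)O[C@H]1C=C(C(=O)OC(C)(C)C)[C@H](CCC2=CCOC2=O)[C@@]2(C)CCCC(C)(C)[C@H]12 | intermediate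
23 | 6α-[(2R)-2-methylbutanoyloxy]labda-7,13-dien-16,15-olid-17-oic acid (CNP0150853.1) | CC[C@@H](C)C(=O)O[C@H]1C=C(C(=O)O)[C@H](CCC2=CCOC2=O)[C@@]2(C)CCCC(C)(C)[C@H]12 | target

**Step count**

Total: 13 steps. Longest linear sequence: 11 steps (1, 2, 5–13; the alkene branch 3, 4, 5–13 is equally long).

**Steps most likely to fail**

1. Step 5 (new method). The hindered alkene may not add at all below the temperature of CO2 loss, the ester may reverse the regiochemistry, or addition may occur exo instead of endo; the step also gives no absolute control.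
Fallback, known chemistry only: it sets out from 15, the fragment of the route that is kept, and takes the decalin with C5, C9 and C10 already set from commercial (+)-sclareolide F1. LiAlH4 in THF should give the 8α,12-diol F2, and TBSCl/imidazole the primary silyl ether F3. SOCl2–pyridine at −78 °C should dehydrate the equatorial tertiary alcohol mainly to the exocyclic alkene F4, and ozonolysis (O3, then Me2S) gives the 8-ketone F5. Kinetic enolisation towards C7 and triflation (KHMDS, PhNTf2) give the Δ7 enol triflate F6. Pd-catalysed hydroxycarbonylation (Pd(OAc)2, dppf, CO, KOAc, DMSO) gives the unsaturated acid F7, and Boc2O/DMAP/tBuOH its tert-butyl ester F8. Allylic oxidation at C6 (CrO3–3,5-dimethylpyrazole) gives the enone F9, and HF·pyridine the primary alcohol F10. I2/PPh3/imidazole gives the iodide F11, and zinc insertion (Zn, LiCl, THF) the alkylzinc iodide F12, which is joined to 15 by Negishi coupling (Pd2(dba)3, SPhos). The fallback comes back to the route at 19; steps 5–10 are bypassed.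

2. Step 10. The C9 configuration may be lost, or the double bond may move to C8=C9, through the extended dienolate (γ-deprotonation) while C5 equilibrates; the butenolide may also isomerise under base.
Fallback: it sets out from 18. Zn/AcOH reduces the 4-oxo-2-enoate to the saturated keto ester F13, in which C9 is no longer acidic. DBU in warm toluene then equilibrates only C5 (and C8) to the trans-fused keto ester F14. Dehydrogenation with IBX in DMSO re-introduces the double bond, which can only form between C7 and C8, and the fallback comes back to the route at 19.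

3. Step 12. The oxyphosphonium ion may not form at the hindered axial alcohol, or may eliminate towards the 5,7-diene (anti-periplanar H5) instead of undergoing substitution.
Fallback: it sets out from 20. Meerwein–Ponndorf–Verley/Oppenauer equilibration (Al(OiPr)3, iPrOH, a little acetone, warm toluene) through ketone 19 should drain the axial alcohol into the thermodynamically preferred equatorial 6α-alcohol F15. F15 is then acylated with retention by 21 under Steglich conditions (EDC·HCl, DMAP), and the fallback comes back to the route at 22.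

**Further compounds**

F1 | step 5 | (+)-sclareolide | C1C[C@@]3(C)OC(=O)C[C@@H]3[C@@]2(C)CCCC(C)(C)[C@H]12
F2 | step 5 | 13,14,15,16-tetranorlabdane-8α,12-diol | C1C[C@@](C)(O)[C@H](CCO)[C@@]2(C)CCCC(C)(C)[C@H]12
F3 | step 5 | 12-(tert-butyldimethylsilyloxy)-13,14,15,16-tetranorlabdan-8α-ol | C1C[C@@](C)(O)[C@H](CCO[Si](C)(C)C(C)(C)C)[C@@]2(C)CCCC(C)(C)[C@H]12
F4 | step 5 | 12-(tert-butyldimethylsilyloxy)-13,14,15,16-tetranorlabd-8(17)-ene | C1CC(=C)[C@H](CCO[Si](C)(C)C(C)(C)C)[C@@]2(C)CCCC(C)(C)[C@H]12
F5 | step 5 | 12-(tert-butyldimethylsilyloxy)-13,14,15,16,17-pentanorlabdan-8-one | C1CC(=O)[C@H](CCO[Si](C)(C)C(C)(C)C)[C@@]2(C)CCCC(C)(C)[C@H]12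
F6 | step 5 | 12-(tert-butyldimethylsilyloxy)-13,14,15,16,17-pentanorlabd-7-en-8-yl trifluoromethanesulfonate | C1C=C(OS(=O)(=O)C(F)(F)F)[C@H](CCO[Si](C)(C)C(C)(C)C)[C@@]2(C)CCCC(C)(C)[C@H]12
F7 | step 5 | 12-(tert-butyldimethylsilyloxy)-13,14,15,16-tetranorlabd-7-en-17-oic acid | C1C=C(C(=O)O)[C@H](CCO[Si](C)(C)C(C)(C)C)[C@@]2(C)CCCC(C)(C)[C@H]12
F8 | step 5 | tert-butyl 12-(tert-butyldimethylsilyloxy)-13,14,15,16-tetranorlabd-7-en-17-oate | C1C=C(C(=O)OC(C)(C)C)[C@H](CCO[Si](C)(C)C(C)(C)C)[C@@]2(C)CCCC(C)(C)[C@H]12
F9 | step 5 | tert-butyl 12-(tert-butyldimethylsilyloxy)-6-oxo-13,14,15,16-tetranorlabd-7-en-17-oate | O=C1C=C(C(=O)OC(C)(C)C)[C@H](CCO[Si](C)(C)C(C)(C)C)[C@@]2(C)CCCC(C)(C)[C@H]12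
F10 | step 5 | tert-butyl 12-hydroxy-6-oxo-13,14,15,16-tetranorlabd-7-en-17-oate | O=C1C=C(C(=O)OC(C)(C)C)[C@H](CCO)[C@@]2(C)CCCC(C)(C)[C@H]12
F11 | step 5 | tert-butyl 12-iodo-6-oxo-13,14,15,16-tetranorlabd-7-en-17-oate | O=C1C=C(C(=O)OC(C)(C)C)[C@H](CCI)[C@@]2(C)CCCC(C)(C)[C@H]12
F12 | step 5 | tert-butyl 12-(iodozincio)-6-oxo-13,14,15,16-tetranorlabd-7-en-17-oate | O=C1C=C(C(=O)OC(C)(C)C)[C@H](CC[Zn]I)[C@@]2(C)CCCC(C)(C)[C@H]12
F13 | step 10 | tert-butyl 6-oxo-5β-labd-13-en-16,15-olid-17-oate (C8 epimers) | O=C1CC(C(=O)OC(C)(C)C)[C@H](CCC2=CCOC2=O)[C@@]2(C)CCCC(C)(C)[C@@H]12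
F14 | step 10 | tert-butyl 6-oxolabd-13-en-16,15-olid-17-oate (5α-H, C8 epimers) | O=C1CC(C(=O)OC(C)(C)C)[C@H](CCC2=CCOC2=O)[C@@]2(C)CCCC(C)(C)[C@H]12
F15 | step 12 | tert-butyl 6α-hydroxylabda-7,13-dien-16,15-olid-17-oate | O[C@H]1C=C(C(=O)OC(C)(C)C)[C@H](CCC2=CCOC2=O)[C@@]2(C)CCCC(C)(C)[C@H]12
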